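X grows while Z and G meet, so read each earlier run as a step response: a rise with time constant T towards a level.

| flask | Z | G | remark | time |
|---|---|---|---|---|
| green | 0.060 M | 0.057 M | run made earlier |  |
| blue | 0.060 M | 0.038 M | run made earlier |  |
| violet | 0.060 M | 0.086 M | run made earlier |  |
| ochre | 0.030 M | 0.057 M | run made earlier |  |
| south-east | 0.060 M (fed, over 20 min) | 0.0570 M | all else is in the flask from the start; the feed brings no volume worth counting | 8.0 h |
| south-west | 0.060 M (fed, over 3.0 h) | 0.0570 M | all else is in the flask from the start; the feed brings no volume worth counting | 8.0 h |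
| north-east | 0.060 M | 0.0570 M | everything together at the start | 8.0 h |
| north | 0.060 M | 0.0570 M (fed, over 3.0 h) | all else is in the flask from the start; the feed brings no volume worth counting | 8.0 h |

- green (time / h: X / %): 0.500: 4.1; 1.50: 8.0; 3.00: 9.8; 4.00: 10.5; 6.00: 10.6; 8.00: 10.5
- blue (time / h: X / %): 0.417: 2.5; 1.33: 5.4; 2.50: 7.0; 4.00: 7.3; 5.00: 7.0; 6.00: 7.7
- violet (time / h: X / %): 0.417: 5.7; 1.33: 11.3; 2.50: 13.3; 4.00: 15.0; 5.00: 15.6; 6.00: 15.0
- ochre (time / h: X / %): 0.500: 4.5; 1.00: 7.4; 2.00: 11.5; 3.00: 13.5; 6.00: 15.3

(scatter of a reading: 0.3 percentage points)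

* the flask with the highest amount of X, in percent of the Z charged ("all alike" if they lie within 1.5 percentage points) (south-east / south-west / north-east / north / all alike)
* final X, as a percentage of the Z charged, in south-east
* final X, as a percentage of the Z charged, in south-west
* final X, as a percentage of the Z charged, in north-east
* final X, as a percentage of the Z charged, in north

- the analysis behind the earlier runs scatters by 0.3 percentage points, standard deviation

In green the level reads 10.5%, and the reading at 1.50 h puts the knee at 1.05 h. Blue and violet read 0.998 h and 0.978 h, although [G] goes from 0.038 M to 0.086 M. Ochre, with half the Z, reads 1.51 h. So I tie T to Z and call it the clock of Z: the time constant in which Z disappears at a given charge, over these values of [G]. A straight line for 1/T through green and ochre has the slope 9.63 M⁻¹ h⁻¹ on [Z] and the intercept 0.372 h⁻¹.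

The slope at the start is k[G] and the level is k[G]T. Green gives k = 1.76 M⁻¹ h⁻¹ and ochre 1.77 M⁻¹ h⁻¹. This pseudo-first-order rate, 0.100 h⁻¹, is slower than the clock's 0.952 h⁻¹, so X takes a small share of Z.

My reckoning for north-east is the green level, and south-east goes with it, since its 20 min feed is shorter than 1.05 h. In north, X starts with zero slope. On the green clock Z halves by 0.730 h, when a quarter of the G has been fed, so I run the ramp on the ochre clock. That gives k[G]T²/3.0 h·(1 − exp(−3.0 h/T)) = 6.58%. In south-west, feed times clock is 0.0303 M, which is about ochre's charge, so I take ochre's last reading, 15.3%.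

The forecast says north, with 10% in south-east, 6.6% in south-west, 10.5% in north-east and 10.6% in north. Its ground for south-west is “G decays before Z arrives”. We part on which charge perishes: I put the clock on Z.

The flasks give 10.9% in south-east, 12.7% in south-west, 10.6% in north-east and 6.19% in north, so south-west stands highest, though below my 15.3%.

    Z + X → J (k = 1.50 M⁻¹ h⁻¹)
    X ⇌ E (K = 0.620, k = 0.0690 h⁻¹)
    2 Z → L (k = 10.0 M⁻¹ h⁻¹)
    Z + G → X (k = 2.10 M⁻¹ h⁻¹)
    Z → D (k = 0.140 h⁻¹)

North holds 14.5% of its Z at 3.00 h, when its feed of G ends, and it gives 6.19% against my 6.58%. With 0.015 M of Z in the same flask, the clock at half that charge stretches from 1.51 h to 2.25 h. The same ramp then gives 12.4%, and that flask ends at 13.9%.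

The numbers in the tables stem from a simulated flask with constants of no real substance, noise included.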